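(The earlier runs and the new flask stem from a simulated flask with made-up constants; noise was put on by code.)

At a time of reading of 4.00 d the autumn run stands at its highest target reading, so the reckoning starts from that reading.

| setting | autumn | dusk | winter | flask |
|---|---|---|---|---|
| substrate | 0.30 M | 0.30 M | 0.60 M | 0.30 M |
| partner | 0.33 M | 0.33 M | 0.33 M | 0.330 M |
| protic impurity | 0.0075 M | 0.030 M | 0.015 M | 0.0150 M |
| remark | run made earlier | run made earlier | run made earlier |  |
| time |  |  |  | 15 d |

| run | time / d | target / % | substrate / % |
|---|---|---|---|
| autumn | 1.04 | 24 | 21 |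
| autumn | 2.08 | 32 | 11 |
| autumn | 4.00 | 33 | 5 |
| autumn | 8.00 | 31 | 4 |
| autumn | 15.0 | 26 | 3 |
| dusk | 1.04 | 25 | 22 |
| dusk | 2.08 | 28 | 10 |
| dusk | 4.00 | 29 | 10 |
| dusk | 8.00 | 29 | 3 |
| dusk | 15.0 | 22 | 5 |
| winter | 1.04 | 16 | 11 |
| winter | 2.08 | 18 | 7 |
| winter | 4.00 | 19 | 4 |
| winter | 8.00 | 19 | 4 |
| winter | 15.0 | 15 | 3 |

(standard deviation of a reading: 1.5 percentage points)

- the moment within 15 d at which there is most target
- the amount of target, in percent of the substrate charged, at that time
- the first time at which target reaches 22 %, in the same percent, in d



The flask carries more protic impurity than autumn and less than dusk, with the same substrate and partner. The autumn peak reading, 33 %, is therefore taken as a bound from above on the peak of the flask, and the dusk reading, 29 %, as a bound from below.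

To tighten the bracket, the changing fate of the substrate is replaced by its mean since the start, read at 4.00 d:

(substrate gone − target) / target: autumn 1.88, dusk 2.10, mean 1.99

This mean, the substrate lost per substrate turned into target, is the loss ratio, a selectivity factor. With the substrate left taken as the mean of the two readings, 7.50 %:

peak target = (1 − substrate left) / (1 + loss ratio) = 30.9 %, between 29.8 % and 32.1 %

Winter, with twice the substrate, the same partner and the protic impurity of the flask, reads 4.05, twice the mean, so the ratio is taken as proportional to the substrate charged.

The forecast gives 31 % at 4 d and the asked level at 0.75 d, says of its peak “that estimate is fairly firm”, and stands inside this bracket.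

The flask gives 31.5 % at 3.77 d and first holds 22 % of target at 0.746 d.

    substrate + partner ⇌ target + by-product (K = 1.90, k = 0.0860 M⁻¹ h⁻¹)
    partner + protic impurity → quenched reagent (k = 1.70 M⁻¹ h⁻¹)
    2 substrate → self-condensation product (k = 0.150 M⁻¹ h⁻¹)

At 3.77 d the flask holds 31.5 % of target and 7.09 % of substrate, a loss ratio of 1.95 against the carried 1.99. The curve beneath that mean is far from flat: in the flask, the rate of substrate use by self-condensation over that by the forward rate of the step to target runs from 3.2 at the start to 0.20 at 15.0 d. For a neighbour flask charged with 0.18 M of substrate, proportion gives a ratio of 1.19 and, with the same substrate left, a peak of 42.2 %. That neighbour reaches 42.7 % and holds 39.6 % at 15.0 d.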